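**Plan**
- Cuts: the C3–O ester bond (trienoic acid off); C8=O and C12–OH are traced back to a furan spanning C7, C8, C11, C12; C1–C2 and C5–C10 are cut together as an intramolecular [4+2]; then C5–C6 (Negishi), C9–C10 (vinyl addition) and C2=C3 (ester methylenation).
- Forward: the furan is made first and the chain is joined at C5–C6. Rings A and B then arise together in step 9. C9, C4 and C3 are adjusted, the trienoate is attached, and the furan is opened last.
- Enabling feature: in ring A the C3 oxygen is para to C10, and C10 carries the C9 oxygen. C2=C3(OMe)–C4=C5 and C1=C10–C9=O are therefore a polarity-matched 2-oxydiene/vinyl ketone pair. C7 and C8 of ring B are sp2 and, as furan carbons, hold the tether C6–C7=C8–C9 cisoid.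
- Stereochemistry: C5/C10 from the catalyst-controlled endo cycloaddition of the (E)-diene; C9 from CBS reduction; C4 by equilibration and C3 by thermodynamically controlled reduction, both steered by the 9β-silyloxy group; C7=C11 (Z) from the furan ring; the (E,E,E)-triene from carboalumination and Heck coupling.

Key step: step 9

Remark: eremophilane numbering is used (ring A C1–C5/C10, ring B C5–C10, C11–C13 on C7, C14 on C5, C15 on C4; β is the face of 5-CH3 and 10-H), "8,12-epoxyeremophila-7,11-diene" denotes the fused furan, and the target is assumed to be handled in the open hydroxy-enone form drawn, in equilibrium with its cyclic hemiketal.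

Step 1
Reactants: 1 methyl 4,4-dimethoxy-3-oxobutanoate; 2 chloroacetone
Product: 4 methyl 2-(dimethoxymethyl)-4-methylfuran-3-carboxylate, via hydroxydihydrofuran 3 (not isolated)
Conditions: pyridine, 60 °C; then TsOH·H2O (cat.), HC(OMe)3, MeOH, 25 °C
Reagents that add atoms: none
Why: Feist–Benary furan synthesis, in which the enolate of 1 adds to the ketone of 2, the enol oxygen closes by 5-exo-tet displacement of chloride to 3, and acid dehydrates 3 while the orthoformate keeps the acetal; the aldol-first order puts the methyl on C4 of the furan and not on C5.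

Step 2
Reactants: 4 methyl 2-(dimethoxymethyl)-4-methylfuran-3-carboxylate
Product: 5 [2-(dimethoxymethyl)-4-methylfuran-3-yl]methanol
Conditions: LiAlH4, THF, 0 °C; aqueous NaOH work-up
Reagents that add atoms: none
Why: LiAlH4 reduces the ester to the primary alcohol, and the acetal is inert to hydride and to the basic work-up.

Step 3
Reactants: 5 [2-(dimethoxymethyl)-4-methylfuran-3-yl]methanol
Product: 7 3-(chloromethyl)-2-(dimethoxymethyl)-4-methylfuran, via mesylate 6 (not isolated)
Conditions: MsCl, Et3N, CH2Cl2, 0 °C; then LiCl, DMF, 25 °C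
Reagents that add atoms: lithium chloride, [Li+].[Cl-]
Why: mesylation followed by SN2 displacement with chloride runs under basic conditions that spare the acetal and the furan.

Step 4
Reactants: 8 methyl 2-methyl-3-oxobutanoate
Product: 9 methyl (2E)-2-methyl-3-(4-methylbenzenesulfonyloxy)but-2-enoate
Conditions: TsCl, N-methylimidazole, Et3N, MeCN, 0 °C (lithium-free)
Reagents that add atoms: p-toluenesulfonyl chloride, Cc1ccc(cc1)S(=O)(=O)Cl
Why: stereoselective enol tosylation of an α-substituted β-keto ester under non-chelating amine conditions should place OTs trans to the ester, and this (E)-geometry later becomes the diene geometry.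

Step 5
Reactants: 7 3-(chloromethyl)-2-(dimethoxymethyl)-4-methylfuran; 9 methyl (2E)-2-methyl-3-(4-methylbenzenesulfonyloxy)but-2-enoate
Product: 12 methyl (2E)-4-(2-formyl-4-methylfuran-3-yl)-2,3-dimethylbut-2-enoate, via furylmethylzinc chloride 10 (not isolated), via acetal ester 11 (not isolated)
Conditions: Zn dust, LiCl, THF, 25 °C; then 9, Pd(OAc)2 (2 mol%), SPhos (2-dicyclohexylphosphino-2',6'-dimethoxybiphenyl, 4 mol%), THF, 50 °C; then 1 M HCl, THF, 0 °C
Reagents that add atoms: water, O
Why: LiCl-assisted zinc insertion and Negishi coupling, in which oxidative addition of zerovalent palladium into the electron-poor enol tosylate and reductive elimination keep the (E)-geometry; the dilute acid of the work-up hydrolyses only the furfural acetal.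

Step 6
Reactants: 12 methyl (2E)-4-(2-formyl-4-methylfuran-3-yl)-2,3-dimethylbut-2-enoate
Product: 13 methyl (2E)-4-[2-(1-hydroxyprop-2-en-1-yl)-4-methylfuran-3-yl]-2,3-dimethylbut-2-enoate (racemic carbinol)
Conditions: CH2=CHMgBr, THF, −78 °C
Reagents that add atoms: vinylmagnesium bromide, C=C[Mg]Br
Why: 1,2-addition of the Grignard reagent to the aldehyde at −78 °C is much faster than attack on the hindered tetrasubstituted conjugated ester; the new carbinol centre is racemic and is removed in step 8.

Step 7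
Reactants: 13 methyl (2E)-4-[2-(1-hydroxyprop-2-en-1-yl)-4-methylfuran-3-yl]-2,3-dimethylbut-2-enoate
Product: 14 1-{3-[(2E)-4-methoxy-2,3-dimethylpenta-2,4-dien-1-yl]-4-methylfuran-2-yl}prop-2-en-1-ol (racemic)
Conditions: Cp2Ti(μ-CH2)(μ-Cl)AlMe2 (3 equiv), pyridine (cat.), THF/toluene, −40 to 0 °C; aqueous NaOH work-up
Reagents that add atoms: Tebbe reagent Cp2Ti(μ-CH2)(μ-Cl)AlMe2, C=[Ti](C1C=CC=C1)C1C=CC=C1.C[Al](C)Cl
Why: Tebbe methylenation ([2+2] of Cp2Ti=CH2 with the ester C=O, then cycloreversion) turns the conjugated ester into the 2-methoxy-1,3-diene without acid or enolisation, so the (E)-alkene is untouched; the hydroxyl only consumes one further equivalent of reagent as a titanium alkoxide.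

Step 8
Reactants: 14 1-{3-[(2E)-4-methoxy-2,3-dimethylpenta-2,4-dien-1-yl]-4-methylfuran-2-yl}prop-2-en-1-ol
Product: 15 1-{3-[(2E)-4-methoxy-2,3-dimethylpenta-2,4-dien-1-yl]-4-methylfuran-2-yl}prop-2-en-1-one
Conditions: activated MnO2, CH2Cl2, 0 °C; filtered through Celite, dried (4 Å molecular sieves) and used at once as a cold solution
Reagents that add atoms: none
Why: MnO2 oxidises the doubly activated (furyl, vinyl) carbinol under neutral conditions that the acid-labile methoxydiene tolerates, so the dienophile is unmasked only at this point and is kept cold to hold back uncatalysed cyclisation.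

Step 9
Reactants: 15 1-{3-[(2E)-4-methoxy-2,3-dimethylpenta-2,4-dien-1-yl]-4-methylfuran-2-yl}prop-2-en-1-one
Product: 16 (5S,10S)-3-methoxy-8,12-epoxyeremophila-3,7,11-trien-9-one (cis-fused)
Conditions: 1-(2-methylphenyl)-3,3-diphenyltetrahydro-1H,3H-pyrrolo[1,2-c][1,3,2]oxazaborole (C24H24BNO, 20 mol%, enantiomer chosen for 16) protonated with Tf2NH (18 mol%), CH2Cl2, −78 to −40 °C; Et3N quench
Reagents that add atoms: none
Why: The protonated oxazaborolidine binds the C9 carbonyl of the furyl vinyl ketone, which the tether holds s-cis (O syn to C1) in the fused transition state, and lowers its LUMO, so that the unsubstituted, enol-ether-activated diene terminus C2 bonds to the enone β-carbon C1 ahead of the C5–C10 bond in a concerted but asynchronous [4+2] transition state, which lets the tetrasubstituted terminus C5 become quaternary late in the event. The closest known reaction types are the oxazaborolidinium-catalysed enantioselective Diels–Alder additions of 2-silyloxydienes to vinyl ketones and the intramolecular Diels–Alder reactions of 1,7,9-decatrien-3-ones. Ring A closes as the six-membered cycloadduct ring that holds both new bonds, and ring B closes through the C5–C10 bond as a six-membered ring in the fused mode, its four-atom tether C6–C7=C8–C9 being held cisoid by the furan. The cis fusion at C5/C10 follows from the (E)-diene (tether outside, methyl inside) reacting with the tether carbonyl endo, and the absolute configuration (5S,10S here, which is 5R,10S in the target) comes from the catalyst, which covers one face of the bound enone; the catalyst enantiomer is chosen to deliver 5S,10S, and the sense of induction would be confirmed by chemical correlation of alcohol 17. The step needs regio-, endo- and π-facial selectivity: regiochemistry is fixed by the tether and the matched polarity, endo selectivity is expected because the conjugating ketone lies inside the tether, and facial selectivity rests on the catalyst at −78 °C, where the uncatalysed reaction of the hindered diene should be negligible.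

Step 10
Reactants: 16 (5S,10S)-3-methoxy-8,12-epoxyeremophila-3,7,11-trien-9-one
Product: 17 (5S,9R,10S)-3-methoxy-8,12-epoxyeremophila-3,7,11-trien-9-ol
Conditions: 1-methyl-3,3-diphenyltetrahydro-1H,3H-pyrrolo[1,2-c][1,3,2]oxazaborole (C18H20BNO, 0.5 equiv, the enantiomer that delivers the 9R alcohol), catecholborane, toluene, −78 °C; aqueous NaOH work-up
Reagents that add atoms: none
Why: Corey–Bakshi–Shibata reduction, in which the furyl ring acts as the large group and the chosen catalyst enantiomer should deliver hydride to the face giving the 9R alcohol (OH cis to 10-H) under reagent control, while catecholborane at −78 °C leaves the enol ether and the furan alone.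

Step 11
Reactants: 17 (5S,9R,10S)-3-methoxy-8,12-epoxyeremophila-3,7,11-trien-9-ol
Product: 19 (4R,5S,9R,10S)-9-(tert-butyldimethylsilyloxy)-8,12-epoxyeremophila-7,11-dien-3-one, via silyl ether 18 (not isolated)
Conditions: TBSOTf, 2,6-lutidine, CH2Cl2, −78 °C; then aqueous oxalic acid, THF, 25 to 40 °C
Reagents that add atoms: tert-butyldimethylsilyl trifluoromethanesulfonate, CC(C)(C)[Si](C)(C)OS(=O)(=O)C(F)(F)F; water, O
Why: silylation of the hindered furfuryl alcohol and mild acid hydrolysis of the methyl enol ether by protonation at C4; C4 is epimerisable next to the new ketone and should settle as the 4β-methyl (4R) isomer, because with the 9β-silyloxy group pseudoequatorial the cis-decalin holds the C5 methyl axial on ring A and only the 4β-methyl is then equatorial.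

Step 12
Reactants: 19 (4R,5S,9R,10S)-9-(tert-butyldimethylsilyloxy)-8,12-epoxyeremophila-7,11-dien-3-one
Product: 20 (3R,4R,5R,9R,10S)-9-(tert-butyldimethylsilyloxy)-8,12-epoxyeremophila-7,11-dien-3-ol
Conditions: SmI2, H2O, Et3N, THF, 0 °C
Reagents that add atoms: none
Why: ketyl-type reduction by divalent samarium goes through a carbinyl anion that keeps the bulky O–Sm group equatorial, away from the syn-axial C5 methyl, so the equatorial 3α (3R) alcohol should form as in dissolving-metal reductions, whereas hydride reagents would attack from the open equatorial side and give the axial epimer.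

Step 13
Reactants: 21 (2E)-oct-2-enal
Product: 22 (3E)-non-3-en-1-yne
Conditions: Me3SiCHN2, LDA, THF, −78 to 25 °C
Reagents that add atoms: trimethylsilyldiazomethane, C[Si](C)(C)C=[N+]=[N-]
Why: Colvin homologation, in which the lithiated diazo reagent adds to the aldehyde, Peterson elimination and loss of N2 give an alkylidene carbene, and its 1,2-shift forms the terminal alkyne without touching the (E)-alkene.

Step 14
Reactants: 22 (3E)-non-3-en-1-yne
Product: 24 (1E,3E)-1-iodo-2-methylnona-1,3-diene, via alkenylalane 23 (not isolated)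
Conditions: Me3Al, Cp2ZrCl2 (20 mol%), CH2Cl2, 0 to 25 °C; then I2, THF, −30 to 0 °C
Reagents that add atoms: trimethylaluminium, C[Al](C)C; iodine, II
Why: zirconium-catalysed Negishi carboalumination adds CH3 and Al syn across the terminal alkyne with the methyl on the internal carbon, and iodinolysis with retention fixes the trisubstituted (E)-alkene.

Step 15
Reactants: 24 (1E,3E)-1-iodo-2-methylnona-1,3-diene; 25 acrylic acid
Product: 26 (2E,4E,6E)-5-methyldodeca-2,4,6-trienoic acid
Conditions: Pd(OAc)2 (5 mol%), Bu4NCl, K2CO3, DMF, 40 °C; acidify to pH 3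
Reagents that add atoms: none
Why: Heck reaction under phase-transfer conditions, in which syn carbopalladation of the acrylate and syn β-hydride elimination give the new (E)-alkene and the dienyl iodide geometry is retained.

Step 16
Reactants: 20 (3R,4R,5R,9R,10S)-9-(tert-butyldimethylsilyloxy)-8,12-epoxyeremophila-7,11-dien-3-ol; 26 (2E,4E,6E)-5-methyldodeca-2,4,6-trienoic acid
Product: 28 (3R,4R,5R,9R,10S)-9-(tert-butyldimethylsilyloxy)-8,12-epoxyeremophila-7,11-dien-3-yl (2E,4E,6E)-5-methyldodeca-2,4,6-trienoate, via mixed anhydride 27 (not isolated)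
Conditions: 2,4,6-trichlorobenzoyl chloride, Et3N, THF, 25 °C; then 20, 4-(dimethylamino)pyridine, toluene, 25 °C
Reagents that add atoms: none
Why: Yamaguchi esterification through the mixed anhydride acylates the only free hydroxyl, the equatorial secondary C3–OH, with retention at C3.

Step 17
Reactants: 28 (3R,4R,5R,9R,10S)-9-(tert-butyldimethylsilyloxy)-8,12-epoxyeremophila-7,11-dien-3-yl (2E,4E,6E)-5-methyldodeca-2,4,6-trienoate
Product: 31 (3R,4R,5R,9R,10S,7(11)Z)-9-(tert-butyldimethylsilyloxy)-12-hydroxy-8-oxoeremophil-7(11)-en-3-yl (2E,4E,6E)-5-methyldodeca-2,4,6-trienoate, via endoperoxide 29 (not isolated), via keto-enal 30 (not isolated)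
Conditions: O2, hν (>590 nm), 5,10,15,20-tetraphenylporphyrin (C44H30N4, 1 mol%), CH2Cl2, −78 °C; then Me2S, −78 to 0 °C, dark; then LiAlH(OtBu)3, THF, −78 °C
Reagents that add atoms: dioxygen, O=O
Why: [4+2] addition of singlet oxygen to the electron-rich trialkylfuran (expected to be far faster than to the ester-conjugated triene) gives the endoperoxide, Me2S reduces it to the (Z)-4-oxo-enal with the alkene geometry fixed by the former ring, and the bulky hydride should reduce only the aldehyde and not the hindered α-silyloxy enone or the ester.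

Step 18
Reactants: 31 (3R,4R,5R,9R,10S,7(11)Z)-9-(tert-butyldimethylsilyloxy)-12-hydroxy-8-oxoeremophil-7(11)-en-3-yl (2E,4E,6E)-5-methyldodeca-2,4,6-trienoate
Product: 32 (3R,4R,5R,9R,10S,7(11)Z)-9,12-dihydroxy-8-oxoeremophil-7(11)-en-3-yl (2E,4E,6E)-5-methyldodeca-2,4,6-trienoate (CNP0226738.1)
Conditions: HF·pyridine, excess pyridine, THF, 0 to 25 °C
Reagents that add atoms: none
Why: fluoride cleavage of the secondary silyl ether under pyridine-buffered conditions, which should avoid acid-promoted cyclodehydration of the (Z)-γ-hydroxy enone back to a furan.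

**Compound list**
1 | methyl 4,4-dimethoxy-3-oxobutanoate | COC(=O)CC(=O)C(OC)OC | starting material
2 | chloroacetone | CC(=O)CCl | starting material
3 | methyl 2-(dimethoxymethyl)-4-hydroxy-4-methyl-4,5-dihydrofuran-3-carboxylate (racemic) | COC(=O)C1=C(C(OC)OC)OCC1(C)O | intermediate (not isolated)
4 | methyl 2-(dimethoxymethyl)-4-methylfuran-3-carboxylate | COC(=O)c1c(C)coc1C(OC)OC | intermediate
5 | [2-(dimethoxymethyl)-4-methylfuran-3-yl]methanol | OCc1c(C)coc1C(OC)OC | intermediate
6 | [2-(dimethoxymethyl)-4-methylfuran-3-yl]methyl methanesulfonate | CS(=O)(=O)OCc1c(C)coc1C(OC)OC | intermediate (not isolated)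
7 | 3-(chloromethyl)-2-(dimethoxymethyl)-4-methylfuran | ClCc1c(C)coc1C(OC)OC | intermediate
8 | methyl 2-methyl-3-oxobutanoate | COC(=O)C(C)C(C)=O | starting material
9 | methyl (2E)-2-methyl-3-(4-methylbenzenesulfonyloxy)but-2-enoate | COC(=O)/C(C)=C(\C)OS(=O)(=O)c1ccc(C)cc1 | intermediate
10 | {[2-(dimethoxymethyl)-4-methylfuran-3-yl]methyl}zinc chloride | Cl[Zn]Cc1c(C)coc1C(OC)OC | intermediate (not isolated)
11 | methyl (2E)-4-[2-(dimethoxymethyl)-4-methylfuran-3-yl]-2,3-dimethylbut-2-enoate | COC(=O)/C(C)=C(\C)Cc1c(C)coc1C(OC)OC | intermediate (not isolated)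
12 | methyl (2E)-4-(2-formyl-4-methylfuran-3-yl)-2,3-dimethylbut-2-enoate | COC(=O)/C(C)=C(\C)Cc1c(C)coc1C=O | intermediate
13 | methyl (2E)-4-[2-(1-hydroxyprop-2-en-1-yl)-4-methylfuran-3-yl]-2,3-dimethylbut-2-enoate (racemic carbinol) | COC(=O)/C(C)=C(\C)Cc1c(C)coc1C(O)C=C | intermediate
14 | 1-{3-[(2E)-4-methoxy-2,3-dimethylpenta-2,4-dien-1-yl]-4-methylfuran-2-yl}prop-2-en-1-ol (racemic) | C=C(OC)/C(C)=C(\C)Cc1c(C)coc1C(O)C=C | intermediate
15 | 1-{3-[(2E)-4-methoxy-2,3-dimethylpenta-2,4-dien-1-yl]-4-methylfuran-2-yl}prop-2-en-1-one | C=C(OC)/C(C)=C(\C)Cc1c(C)coc1C(=O)C=C | intermediate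
16 | (5S,10S)-3-methoxy-8,12-epoxyeremophila-3,7,11-trien-9-one | COC1=C(C)[C@@]2(C)Cc3c(C)coc3C(=O)[C@H]2CC1 | intermediate
17 | (5S,9R,10S)-3-methoxy-8,12-epoxyeremophila-3,7,11-trien-9-ol | COC1=C(C)[C@@]2(C)Cc3c(C)coc3[C@H](O)[C@H]2CC1 | intermediate
18 | (5S,9R,10S)-9-(tert-butyldimethylsilyloxy)-3-methoxy-8,12-epoxyeremophila-3,7,11-triene | COC1=C(C)[C@@]2(C)Cc3c(C)coc3[C@H](O[Si](C)(C)C(C)(C)C)[C@H]2CC1 | intermediate (not isolated)
19 | (4R,5S,9R,10S)-9-(tert-butyldimethylsilyloxy)-8,12-epoxyeremophila-7,11-dien-3-one | O=C1CC[C@@H]2[C@@H](O[Si](C)(C)C(C)(C)C)c3occ(C)c3C[C@]2(C)[C@H]1C | intermediate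
20 | (3R,4R,5R,9R,10S)-9-(tert-butyldimethylsilyloxy)-8,12-epoxyeremophila-7,11-dien-3-ol | O[C@@H]1CC[C@@H]2[C@@H](O[Si](C)(C)C(C)(C)C)c3occ(C)c3C[C@]2(C)[C@H]1C | intermediate
21 | (2E)-oct-2-enal | CCCCC/C=C/C=O | starting material
22 | (3E)-non-3-en-1-yne | CCCCC/C=C/C#C | intermediate
23 | dimethyl[(1E,3E)-2-methylnona-1,3-dien-1-yl]alane | CCCCC/C=C/C(C)=C/[Al](C)C | intermediate (not isolated)
24 | (1E,3E)-1-iodo-2-methylnona-1,3-diene | CCCCC/C=C/C(C)=C/I | intermediate
25 | acrylic acid | C=CC(=O)O | starting material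
26 | (2E,4E,6E)-5-methyldodeca-2,4,6-trienoic acid | CCCCC/C=C/C(C)=C/C=C/C(=O)O | intermediate
27 | (2E,4E,6E)-5-methyldodeca-2,4,6-trienoic 2,4,6-trichlorobenzoic anhydride | CCCCC/C=C/C(C)=C/C=C/C(=O)OC(=O)c1c(Cl)cc(Cl)cc1Cl | intermediate (not isolated)
28 | (3R,4R,5R,9R,10S)-9-(tert-butyldimethylsilyloxy)-8,12-epoxyeremophila-7,11-dien-3-yl (2E,4E,6E)-5-methyldodeca-2,4,6-trienoate | CCCCC/C=C/C(C)=C/C=C/C(=O)O[C@@H]1CC[C@@H]2[C@@H](O[Si](C)(C)C(C)(C)C)c3occ(C)c3C[C@]2(C)[C@H]1C | intermediate
29 | 8,12-epidioxide (furan endoperoxide) of 28 | CCCCC/C=C/C(C)=C/C=C/C(=O)O[C@@H]1CC[C@@H]2[C@@H](O[Si](C)(C)C(C)(C)C)C34OOC(O3)C(C)=C4C[C@]2(C)[C@H]1C | intermediate (not isolated)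
30 | (3R,4R,5R,9R,10S,7(11)Z)-9-(tert-butyldimethylsilyloxy)-8,12-dioxoeremophil-7(11)-en-3-yl (2E,4E,6E)-5-methyldodeca-2,4,6-trienoate | CCCCC/C=C/C(C)=C/C=C/C(=O)O[C@@H]1CC[C@@H]2[C@@H](O[Si](C)(C)C(C)(C)C)C(=O)/C(=C(/C)C=O)C[C@]2(C)[C@H]1C | intermediate (not isolated)
31 | (3R,4R,5R,9R,10S,7(11)Z)-9-(tert-butyldimethylsilyloxy)-12-hydroxy-8-oxoeremophil-7(11)-en-3-yl (2E,4E,6E)-5-methyldodeca-2,4,6-trienoate | CCCCC/C=C/C(C)=C/C=C/C(=O)O[C@@H]1CC[C@@H]2[C@@H](O[Si](C)(C)C(C)(C)C)C(=O)/C(=C(/C)CO)C[C@]2(C)[C@H]1C | intermediate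
32 | (3R,4R,5R,9R,10S,7(11)Z)-9,12-dihydroxy-8-oxoeremophil-7(11)-en-3-yl (2E,4E,6E)-5-methyldodeca-2,4,6-trienoate | CCCCC/C=C/C(C)=C/C=C/C(=O)O[C@@H]1CC[C@@H]2[C@@H](O)C(=O)/C(=C(/C)CO)C[C@]2(C)[C@H]1C | target

**Totals**
Total steps: 18. Longest linear sequence: 14 steps (1, 2, 3, 5, 6, 7, 8, 9, 10, 11, 12, 16, 17, 18).

**Steps most likely to fail**

Step 9. What may go wrong: insufficient π-facial discrimination by the catalyst on this hindered aryl vinyl ketone, uncatalysed cyclisation of 15 before the catalyst is added, erosion of endo (cis) selectivity, acid-induced loss of the methoxydiene before cyclisation, or diversion of the bound enone into a hetero-[4+2] with the enol ether. The fallback sets out from 15 and comes back at 17. Cyclisation of 15 with Me2AlCl (CH2Cl2, −78 °C) or by heating in toluene should give the racemic cis-fused adduct, that is 16 together with its enantiomer (5R,10R)-3-methoxy-8,12-epoxyeremophila-3,7,11-trien-9-one F1. Reduction of this racemate under the conditions of step 10, where the catalyst and not the substrate sets C9, should turn 16 into 17 and F1 into the diastereomeric (5R,9R,10R)-3-methoxy-8,12-epoxyeremophila-3,7,11-trien-9-ol F2. The two alcohols are diastereomers and would be separated by chromatography, and 17 enters step 11.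

Step 17. What may go wrong: competing photooxygenation or sensitised E/Z isomerisation of the trienoate, isomerisation or cyclisation of the (Z)-oxo-enal before it is reduced, or over-reduction at C8. The fallback sets out from 20 and comes back at 32; it opens the furan before the triene is present. Photooxygenation of 20 and Me2S reduction under the step 17 conditions should pass through the 8,12-epidioxide of 20 F3 and give (3R,4R,5R,9R,10S,7(11)Z)-9-(tert-butyldimethylsilyloxy)-3-hydroxy-8-oxoeremophil-7(11)-en-12-al F4, which LiAlH(OtBu)3 should reduce to (3R,4R,5R,9R,10S,7(11)Z)-9-(tert-butyldimethylsilyloxy)-3,12-dihydroxyeremophil-7(11)-en-8-one F5. TBSCl and imidazole at 0 °C should then silylate only the primary allylic hydroxyl to give (3R,4R,5R,9R,10S,7(11)Z)-9,12-bis(tert-butyldimethylsilyloxy)-3-hydroxyeremophil-7(11)-en-8-one F6, Yamaguchi esterification with 26 (through 27) should give (3R,4R,5R,9R,10S,7(11)Z)-9,12-bis(tert-butyldimethylsilyloxy)-8-oxoeremophil-7(11)-en-3-yl (2E,4E,6E)-5-methyldodeca-2,4,6-trienoate F7, and HF·pyridine buffered with pyridine removes both silyl groups to give 32.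

Step 10. What may go wrong: weak reagent control with an α-branched aryl ketone or a mismatched substrate bias, so that hydride arrives mainly on the wrong face of C9. The fallback sets out from 16 and comes back at 17. The 9S epimer, (5S,9S,10S)-3-methoxy-8,12-epoxyeremophila-3,7,11-trien-9-ol F8, is then made on purpose (NaBH4/CeCl3 or the oxazaborolidine enantiomer that leads to 9S, whichever is the more selective). It is inverted by Mitsunobu reaction with 4-nitrobenzoic acid (PPh3, DIAD, THF, 0 °C) to (5S,9R,10S)-3-methoxy-8,12-epoxyeremophila-3,7,11-trien-9-yl 4-nitrobenzoate F9. Methanolysis (K2CO3, MeOH) then gives 17.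

Further compounds
F1 | step 9 | (5R,10R)-3-methoxy-8,12-epoxyeremophila-3,7,11-trien-9-one | COC1=C(C)[C@]2(C)Cc3c(C)coc3C(=O)[C@@H]2CC1
F2 | step 9 | (5R,9R,10R)-3-methoxy-8,12-epoxyeremophila-3,7,11-trien-9-ol | COC1=C(C)[C@]2(C)Cc3c(C)coc3[C@H](O)[C@@H]2CC1
F3 | step 17 | 8,12-epidioxide of 20 | O[C@@H]1CC[C@@H]2[C@@H](O[Si](C)(C)C(C)(C)C)C34OOC(O3)C(C)=C4C[C@]2(C)[C@H]1C
F4 | step 17 | (3R,4R,5R,9R,10S,7(11)Z)-9-(tert-butyldimethylsilyloxy)-3-hydroxy-8-oxoeremophil-7(11)-en-12-al | O[C@@H]1CC[C@@H]2[C@@H](O[Si](C)(C)C(C)(C)C)C(=O)/C(=C(/C)C=O)C[C@]2(C)[C@H]1C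
F5 | step 17 | (3R,4R,5R,9R,10S,7(11)Z)-9-(tert-butyldimethylsilyloxy)-3,12-dihydroxyeremophil-7(11)-en-8-one | O[C@@H]1CC[C@@H]2[C@@H](O[Si](C)(C)C(C)(C)C)C(=O)/C(=C(/C)CO)C[C@]2(C)[C@H]1C
F6 | step 17 | (3R,4R,5R,9R,10S,7(11)Z)-9,12-bis(tert-butyldimethylsilyloxy)-3-hydroxyeremophil-7(11)-en-8-one | O[C@@H]1CC[C@@H]2[C@@H](O[Si](C)(C)C(C)(C)C)C(=O)/C(=C(/C)CO[Si](C)(C)C(C)(C)C)C[C@]2(C)[C@H]1C
F7 | step 17 | (3R,4R,5R,9R,10S,7(11)Z)-9,12-bis(tert-butyldimethylsilyloxy)-8-oxoeremophil-7(11)-en-3-yl (2E,4E,6E)-5-methyldodeca-2,4,6-trienoate | CCCCC/C=C/C(C)=C/C=C/C(=O)O[C@@H]1CC[C@@H]2[C@@H](O[Si](C)(C)C(C)(C)C)C(=O)/C(=C(/C)CO[Si](C)(C)C(C)(C)C)C[C@]2(C)[C@H]1C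
F8 | step 10 | (5S,9S,10S)-3-methoxy-8,12-epoxyeremophila-3,7,11-trien-9-ol | COC1=C(C)[C@@]2(C)Cc3c(C)coc3[C@@H](O)[C@H]2CC1
F9 | step 10 | (5S,9R,10S)-3-methoxy-8,12-epoxyeremophila-3,7,11-trien-9-yl 4-nitrobenzoate | COC1=C(C)[C@@]2(C)Cc3c(C)coc3[C@H](OC(=O)c4ccc(cc4)[N+](=O)[O-])[C@H]2CC1
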